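Ring atoms: C1 (heptenyl), C2 (hydroxymethyl), C3 (carbinol), C4/C5 (oxirane, C5 quaternary), C6 (ketone). The route rests on removing C1: the C6(=O)–C1=C2 enone is traced to a 2-bromoenone and this to a cyclopentanone in which C6 is bonded directly to C2. The key step exploits the fact that C3, C4 and C5 of the cyclohexenone ring correspond to an anti-epoxidised 4-silyloxycyclopentanone: dibromocarbene adds to its C6=C2 silyl enol ether and the adduct opens, inserting C1, enlarging the ring to six atoms and leaving bromine on C1 for cross-coupling. The precursor is the trimethylsilyl enol ether of a 2,3-epoxy-4-silyloxy-5-(silyloxymethyl)cyclopentanone carrying the tert-butyl enoate chain on C5.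

Key step: step 9

Remarks on the chemistry:
- Assumption: the target descriptors correspond to (1S,5R,6S) in 7-oxabicyclo[4.1.0]heptene numbering, that is, the C3 hydroxyl anti to the oxirane oxygen. This is taken as intended and is what the (R)-configured silyloxycyclopentenone delivers after epoxidation anti to the silyl ether.
- Ester: a tert-butyl ester is carried. Alkoxide exchange with tert-butoxide in the key step is degenerate, and the ester is removed by acid, so the base-labile γ-hydroxy epoxy enone never meets hydroxide.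
- Hydroxymethyl group: protected as a tert-butyldimethylsilyl ether. It goes on under neutral conditions onto a β-hydroxy ketone, is inert to tert-butoxide and carbene, and leaves together with the C3 silyl ether.
- Transient stereocentres: the carbon bearing the new CH2OH group and the two cyclopropane carbons of the carbene adduct are drawn as the expected isomers. They become sp2 again, so their configuration has no consequence.

Step 1
Reactants: 1 (R)-4-(tert-butyldimethylsilyloxy)cyclopent-2-en-1-one
Product: 2 (R)-4-(tert-butyldimethylsilyloxy)-2-iodocyclopent-2-en-1-one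
Conditions: I2, pyridine, CH2Cl2, 0 °C to rt
Reagents that add atoms: iodine, II
Why: Johnson α-iodination of an enone, in which pyridine adds reversibly to the β-carbon, the enolate is iodinated and pyridine is expelled, places iodine on the α-carbon without touching the silyloxy stereocentre.

Step 2
Reactants: 2 (R)-4-(tert-butyldimethylsilyloxy)-2-iodocyclopent-2-en-1-one; 3 allyltributylstannane
Product: 4 (R)-2-allyl-4-(tert-butyldimethylsilyloxy)cyclopent-2-en-1-one
Conditions: PdCl2(PhCN)2 (5 mol %), AsPh3, CuI, NMP, rt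
Reagents that add atoms: 3 allyltributylstannane, C=CC[Sn](CCCC)(CCCC)CCCC
Why: Stille coupling of an α-iodoenone with an allylstannane, accelerated by AsPh3 and CuI, joins the allyl group to the α-carbon under neutral conditions that leave the silyl ether and its stereocentre intact.

Step 3
Reactants: 4 (R)-2-allyl-4-(tert-butyldimethylsilyloxy)cyclopent-2-en-1-one; 5 tert-butyl methacrylate
Product: 6 tert-butyl (E)-4-[(3R)-3-(tert-butyldimethylsilyloxy)-5-oxocyclopent-1-en-1-yl]-2-methylbut-2-enoate
Conditions: second-generation Grubbs catalyst (5 mol %), 5 (excess), CH2Cl2, 40 °C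
Reagents that add atoms: 5 tert-butyl methacrylate, C=C(C)C(=O)OC(C)(C)C
Why: Olefin cross-metathesis between the terminal allyl alkene and the slowly homodimerising 1,1-disubstituted methacrylate gives the trisubstituted enoate with the ester trans to the chain (E) under thermodynamic control, the electron-poor ring alkene being inert to the catalyst.

Step 4
Reactants: 6 tert-butyl (E)-4-[(3R)-3-(tert-butyldimethylsilyloxy)-5-oxocyclopent-1-en-1-yl]-2-methylbut-2-enoate
Product: 7 tert-butyl (E)-4-[(1S,4R,5S)-4-(tert-butyldimethylsilyloxy)-2-oxo-6-oxabicyclo[3.1.0]hexan-1-yl]-2-methylbut-2-enoate (oxirane anti to the silyloxy group)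
Conditions: 30% H2O2, NaOH (0.2 equiv), MeOH, −20 to 0 °C
Reagents that add atoms: hydrogen peroxide, OO
Why: Weitz–Scheffer nucleophilic epoxidation, in which hydroperoxide adds to the enone β-carbon from the face opposite the adjacent silyloxy group and the enolate closes the oxirane, sets both oxirane carbons (C4 and C5 of the target) anti to the silyl ether, while the less electrophilic, hindered enoate is not attacked.

Step 5
Reactants: 7 tert-butyl (E)-4-[(1S,4R,5S)-4-(tert-butyldimethylsilyloxy)-2-oxo-6-oxabicyclo[3.1.0]hexan-1-yl]-2-methylbut-2-enoate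
Product: 8 tert-butyl (E)-4-[(1S,4R,5S)-4-(tert-butyldimethylsilyloxy)-2-(trimethylsilyloxy)-6-oxabicyclo[3.1.0]hex-2-en-1-yl]-2-methylbut-2-enoate
Conditions: TMSOTf, Et3N, CH2Cl2, −78 to 0 °C
Reagents that add atoms: trimethylsilyl trifluoromethanesulfonate, C[Si](C)(C)OS(=O)(=O)C(F)(F)F
Why: Soft enolisation (silyl triflate and amine) can occur only towards the CH2 group because the other α-carbon is the quaternary oxirane carbon, and it avoids a free metal enolate that could expel the β-silyloxy group.

Step 6
Reactants: 8 tert-butyl (E)-4-[(1S,4R,5S)-4-(tert-butyldimethylsilyloxy)-2-(trimethylsilyloxy)-6-oxabicyclo[3.1.0]hex-2-en-1-yl]-2-methylbut-2-enoate; 9 formaldehyde (37% aqueous solution)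
Product: 10 tert-butyl (E)-4-[(1S,3R,4R,5S)-4-(tert-butyldimethylsilyloxy)-3-(hydroxymethyl)-2-oxo-6-oxabicyclo[3.1.0]hexan-1-yl]-2-methylbut-2-enoate (CH2OH trans to the silyloxy group)
Conditions: 37% aq. HCHO, Yb(OSO2CF3)3 (10 mol %), THF, rt
Reagents that add atoms: 9 formaldehyde, C=O
Why: Lanthanide-triflate-catalysed aqueous Mukaiyama aldol reaction (hydroxymethylation of a silyl enol ether) forms the C–C bond at the only nucleophilic carbon; the new centre should form trans to the neighbouring silyloxy group and is erased again in step 8.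

Step 7
Reactants: 10 tert-butyl (E)-4-[(1S,3R,4R,5S)-4-(tert-butyldimethylsilyloxy)-3-(hydroxymethyl)-2-oxo-6-oxabicyclo[3.1.0]hexan-1-yl]-2-methylbut-2-enoate
Product: 11 tert-butyl (E)-4-[(1S,3R,4R,5S)-4-(tert-butyldimethylsilyloxy)-3-[(tert-butyldimethylsilyloxy)methyl]-2-oxo-6-oxabicyclo[3.1.0]hexan-1-yl]-2-methylbut-2-enoate
Conditions: TBSCl, imidazole, DMF, 0 °C to rt
Reagents that add atoms: tert-butyldimethylsilyl chloride, CC(C)(C)[Si](C)(C)Cl
Why: Imidazole-mediated silylation of the primary alcohol is a standard neutral protection that is fast enough at 0 °C to avoid retro-aldol loss of formaldehyde or dehydration of the β-hydroxy ketone.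

Step 8
Reactants: 11 tert-butyl (E)-4-[(1S,3R,4R,5S)-4-(tert-butyldimethylsilyloxy)-3-[(tert-butyldimethylsilyloxy)methyl]-2-oxo-6-oxabicyclo[3.1.0]hexan-1-yl]-2-methylbut-2-enoate
Product: 12 tert-butyl (E)-4-[(1S,4R,5S)-4-(tert-butyldimethylsilyloxy)-3-[(tert-butyldimethylsilyloxy)methyl]-2-(trimethylsilyloxy)-6-oxabicyclo[3.1.0]hex-2-en-1-yl]-2-methylbut-2-enoate
Conditions: TMSOTf, Et3N, CH2Cl2, −78 to 0 °C
Reagents that add atoms: trimethylsilyl trifluoromethanesulfonate, C[Si](C)(C)OS(=O)(=O)C(F)(F)F
Why: Soft enolisation again, with the single remaining α-hydrogen on the carbon bearing the silyloxymethyl group, gives the tetrasubstituted C6=C2 enol ether regiospecifically, and the absence of a metal enolate suppresses β-elimination of either silyloxy group.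

Step 9
Reactants: 12 tert-butyl (E)-4-[(1S,4R,5S)-4-(tert-butyldimethylsilyloxy)-3-[(tert-butyldimethylsilyloxy)methyl]-2-(trimethylsilyloxy)-6-oxabicyclo[3.1.0]hex-2-en-1-yl]-2-methylbut-2-enoate; 13 bromoform
Product: 15 tert-butyl (E)-4-[(1S,5R,6S)-3-bromo-5-(tert-butyldimethylsilyloxy)-4-[(tert-butyldimethylsilyloxy)methyl]-2-oxo-7-oxabicyclo[4.1.0]hept-3-en-1-yl]-2-methylbut-2-enoate, via siloxy-dibromocyclopropane adduct 14 (not isolated)
Conditions: CHBr3 (2 equiv), KOC(CH3)3 (2.5 equiv), pentane, −30 °C to rt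
Reagents that add atoms: 13 bromoform, BrC(Br)Br
Why: Deprotonation of bromoform and loss of bromide give singlet dibromocarbene, an electrophile that adds in a concerted [2+1] cheletropic step to the most electron-rich alkene present, the tetrasubstituted C6=C2 silyl enol ether, to give the 1-siloxy-dibromocyclopropane 14. Donation from the siloxy oxygen and departure of the endo bromide then drive a disrotatory two-electron electrocyclic opening of the internal C6–C2 bond (cyclopropyl-to-allyl cation rearrangement), and removal of the trimethylsilyl group from the oxocarbenium ion by tert-butoxide leaves the C6 ketone with C1(Br)=C2; the closest known reaction type is the dihalocarbene ring expansion of cyclic trimethylsilyl enol ethers to 2-halocycloalk-2-enones. The only ring closed is the transient cyclopropane, by the cheletropic addition, while the cyclohexenone is not made by a cyclisation at all but by one-carbon growth of the cyclopentane ring. No stereocentre is created in 15: the two cyclopropane centres of 14 return to sp2, so the face of carbene attack does not matter, and C3, C4 and C5 are not touched. The step needs chemoselectivity for the enol ether, which follows from the carbene being electrophilic and the side-chain alkene being deactivated by its ester, and a single site of insertion, which follows from the quaternary C5 leaving C6=C2 as the only possible enol ether; the tert-butyl ester cannot be changed by tert-butoxide.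

Step 10
Reactants: 15 tert-butyl (E)-4-[(1S,5R,6S)-3-bromo-5-(tert-butyldimethylsilyloxy)-4-[(tert-butyldimethylsilyloxy)methyl]-2-oxo-7-oxabicyclo[4.1.0]hept-3-en-1-yl]-2-methylbut-2-enoate; 16 (E)-hept-1-enylboronic acid
Product: 17 tert-butyl (E)-4-[(1S,5R,6S)-5-(tert-butyldimethylsilyloxy)-4-[(tert-butyldimethylsilyloxy)methyl]-3-[(E)-hept-1-enyl]-2-oxo-7-oxabicyclo[4.1.0]hept-3-en-1-yl]-2-methylbut-2-enoate
Conditions: Pd(PPh3)4 (5 mol %), K3PO4, THF/H2O, 40 °C
Reagents that add atoms: 16 (E)-hept-1-enylboronic acid, CCCCC/C=C/B(O)O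
Why: Suzuki–Miyaura coupling of the alkenyl bromide with the alkenylboronic acid proceeds with retention of both alkene geometries and installs the (E)-heptenyl group on C1, the mild phosphate base sparing the epoxy enone, the silyl ethers and the tert-butyl ester.

Step 11
Reactants: 17 tert-butyl (E)-4-[(1S,5R,6S)-5-(tert-butyldimethylsilyloxy)-4-[(tert-butyldimethylsilyloxy)methyl]-3-[(E)-hept-1-enyl]-2-oxo-7-oxabicyclo[4.1.0]hept-3-en-1-yl]-2-methylbut-2-enoate
Product: 18 tert-butyl (E)-4-[(1S,5R,6S)-3-[(E)-hept-1-enyl]-5-hydroxy-4-(hydroxymethyl)-2-oxo-7-oxabicyclo[4.1.0]hept-3-en-1-yl]-2-methylbut-2-enoate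
Conditions: HF·pyridine, pyridine/THF, 0 °C to rt
Reagents that add atoms: none
Why: Fluoride-driven cleavage of both Si–O bonds by buffered hydrogen fluoride (silyl ether deprotection) frees the two alcohols without affecting the oxirane, the dienone or the tert-butyl ester.

Step 12
Reactants: 18 tert-butyl (E)-4-[(1S,5R,6S)-3-[(E)-hept-1-enyl]-5-hydroxy-4-(hydroxymethyl)-2-oxo-7-oxabicyclo[4.1.0]hept-3-en-1-yl]-2-methylbut-2-enoate
Product: 19 (E)-4-[(1S,5R,6S)-3-[(E)-hept-1-enyl]-5-hydroxy-4-(hydroxymethyl)-2-oxo-7-oxabicyclo[4.1.0]hept-3-en-1-yl]-2-methylbut-2-enoic acid (CNP0332048.4)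
Conditions: CF3CO2H/CH2Cl2 (1:4), 0 °C; evaporation, then brief MeOH/H2O to cleave any trifluoroacetate
Reagents that add atoms: none
Why: Acidolysis of the tert-butyl ester by alkyl–oxygen cleavage with loss of isobutene frees the carboxylic acid without hydroxide; cations at C3 or at the hydroxymethyl carbon are disfavoured by the acyl group on C1, so the alcohols, the α-keto oxirane and all three stereocentres should be unaffected.

Compound list
1 | (R)-4-(tert-butyldimethylsilyloxy)cyclopent-2-en-1-one | O=C1C=C[C@H](O[Si](C)(C)C(C)(C)C)C1 | starting material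
2 | (R)-4-(tert-butyldimethylsilyloxy)-2-iodocyclopent-2-en-1-one | O=C1C(I)=C[C@H](O[Si](C)(C)C(C)(C)C)C1 | intermediate
3 | allyltributylstannane | C=CC[Sn](CCCC)(CCCC)CCCC | starting material
4 | (R)-2-allyl-4-(tert-butyldimethylsilyloxy)cyclopent-2-en-1-one | O=C1C(CC=C)=C[C@H](O[Si](C)(C)C(C)(C)C)C1 | intermediate
5 | tert-butyl methacrylate | C=C(C)C(=O)OC(C)(C)C | starting material
6 | tert-butyl (E)-4-[(3R)-3-(tert-butyldimethylsilyloxy)-5-oxocyclopent-1-en-1-yl]-2-methylbut-2-enoate | O=C1C(C/C=C(\C)C(=O)OC(C)(C)C)=C[C@H](O[Si](C)(C)C(C)(C)C)C1 | intermediate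
7 | tert-butyl (E)-4-[(1S,4R,5S)-4-(tert-butyldimethylsilyloxy)-2-oxo-6-oxabicyclo[3.1.0]hexan-1-yl]-2-methylbut-2-enoate | O=C1C[C@@H](O[Si](C)(C)C(C)(C)C)[C@@H]2O[C@]12C/C=C(\C)C(=O)OC(C)(C)C | intermediate
8 | tert-butyl (E)-4-[(1S,4R,5S)-4-(tert-butyldimethylsilyloxy)-2-(trimethylsilyloxy)-6-oxabicyclo[3.1.0]hex-2-en-1-yl]-2-methylbut-2-enoate | C[Si](C)(C)OC1=C[C@@H](O[Si](C)(C)C(C)(C)C)[C@@H]2O[C@]12C/C=C(\C)C(=O)OC(C)(C)C | intermediate
9 | formaldehyde | C=O | starting material
10 | tert-butyl (E)-4-[(1S,3R,4R,5S)-4-(tert-butyldimethylsilyloxy)-3-(hydroxymethyl)-2-oxo-6-oxabicyclo[3.1.0]hexan-1-yl]-2-methylbut-2-enoate | O=C1[C@H](CO)[C@@H](O[Si](C)(C)C(C)(C)C)[C@@H]2O[C@]12C/C=C(\C)C(=O)OC(C)(C)C | intermediate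
11 | tert-butyl (E)-4-[(1S,3R,4R,5S)-4-(tert-butyldimethylsilyloxy)-3-[(tert-butyldimethylsilyloxy)methyl]-2-oxo-6-oxabicyclo[3.1.0]hexan-1-yl]-2-methylbut-2-enoate | O=C1[C@H](CO[Si](C)(C)C(C)(C)C)[C@@H](O[Si](C)(C)C(C)(C)C)[C@@H]2O[C@]12C/C=C(\C)C(=O)OC(C)(C)C | intermediate
12 | tert-butyl (E)-4-[(1S,4R,5S)-4-(tert-butyldimethylsilyloxy)-3-[(tert-butyldimethylsilyloxy)methyl]-2-(trimethylsilyloxy)-6-oxabicyclo[3.1.0]hex-2-en-1-yl]-2-methylbut-2-enoate (key-step precursor) | C[Si](C)(C)OC1=C(CO[Si](C)(C)C(C)(C)C)[C@@H](O[Si](C)(C)C(C)(C)C)[C@@H]2O[C@]12C/C=C(\C)C(=O)OC(C)(C)C | intermediate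
13 | bromoform | BrC(Br)Br | starting material
14 | siloxy-dibromocyclopropane adduct of 12 (CBr2 bridging C6 and C2 on the face anti to the C3 silyloxy group; cyclopentane fused to the oxirane and to the dibromocyclopropane) | C[Si](C)(C)O[C@@]12C(Br)(Br)[C@]1(CO[Si](C)(C)C(C)(C)C)[C@@H](O[Si](C)(C)C(C)(C)C)[C@@H]3O[C@]23C/C=C(\C)C(=O)OC(C)(C)C | intermediate (not isolated)
15 | tert-butyl (E)-4-[(1S,5R,6S)-3-bromo-5-(tert-butyldimethylsilyloxy)-4-[(tert-butyldimethylsilyloxy)methyl]-2-oxo-7-oxabicyclo[4.1.0]hept-3-en-1-yl]-2-methylbut-2-enoate (key-step product) | O=C1C(Br)=C(CO[Si](C)(C)C(C)(C)C)[C@@H](O[Si](C)(C)C(C)(C)C)[C@@H]2O[C@]12C/C=C(\C)C(=O)OC(C)(C)C | intermediate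
16 | (E)-hept-1-enylboronic acid | CCCCC/C=C/B(O)O | starting material
17 | tert-butyl (E)-4-[(1S,5R,6S)-5-(tert-butyldimethylsilyloxy)-4-[(tert-butyldimethylsilyloxy)methyl]-3-[(E)-hept-1-enyl]-2-oxo-7-oxabicyclo[4.1.0]hept-3-en-1-yl]-2-methylbut-2-enoate | CCCCC/C=C/C1=C(CO[Si](C)(C)C(C)(C)C)[C@@H](O[Si](C)(C)C(C)(C)C)[C@@H]2O[C@]2(C/C=C(\C)C(=O)OC(C)(C)C)C1=O | intermediate
18 | tert-butyl (E)-4-[(1S,5R,6S)-3-[(E)-hept-1-enyl]-5-hydroxy-4-(hydroxymethyl)-2-oxo-7-oxabicyclo[4.1.0]hept-3-en-1-yl]-2-methylbut-2-enoate | CCCCC/C=C/C1=C(CO)[C@@H](O)[C@@H]2O[C@]2(C/C=C(\C)C(=O)OC(C)(C)C)C1=O | intermediate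
19 | (E)-4-[(1S,5R,6S)-3-[(E)-hept-1-enyl]-5-hydroxy-4-(hydroxymethyl)-2-oxo-7-oxabicyclo[4.1.0]hept-3-en-1-yl]-2-methylbut-2-enoic acid | CCCCC/C=C/C1=C(CO)[C@@H](O)[C@@H]2O[C@]2(C/C=C(\C)C(=O)O)C1=O | target

Total step count: 12.
Longest linear sequence: 12 steps (1 to 19); the other starting materials enter as single reagents.

Steps most likely to fail

Step 9 (key step). What may go wrong: tert-butoxide may attack silicon of the enol ether, or remove the hydrogen at C3 or the one next to C5 in the side chain, faster than the carbene is transferred. That would return the ketone or open the oxirane towards an aromatised ring. The adduct may also fail to open cleanly. The fallback sets out from 12 and comes back at 17, introducing C1 as CH2 without base and adding the halogen afterwards. The enol ether is cyclopropanated with ZnEt2 and CH2I2 (Furukawa variant of the Simmons–Smith reaction) to the siloxycyclopropane F1. FeCl3 in DMF (Ito–Saegusa oxidative ring opening) cleaves the internal bond to the ring-enlarged β-chloro ketone F2. This loses HCl with CH3CO2Na in methanol to give the 3-substituted cyclohexenone F3. α-Iodination with I2, pyridine and catalytic DMAP gives the 2-iodoenone F4. Suzuki coupling of F4 with 16 under the conditions of step 10 gives 17.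

Step 6. What may go wrong: in water the silyl enol ether may be hydrolysed back to 7 faster than it attacks formaldehyde, the Lewis acid may assist opening of the oxirane, or the aldol may dehydrate to a methylene ketone. The fallback sets out from 7 (8 is not needed) and comes back at 10, replacing the aqueous Lewis-acid aldol by an anhydrous enolate aldol. Ketone 7 is deprotonated with LiN(Si(CH3)3)2 in THF at −78 °C to the lithium enolate F5. This is treated at that temperature with monomeric formaldehyde gas, generated by cracking paraformaldehyde, and quenched cold with aqueous NH4Cl to give 10.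

Step 10. What may go wrong: the aqueous base needed for boron transmetalation may remove the C3 hydrogen of the epoxy enone and start oxirane opening, or oxidative addition into the hindered bromide may be so slow that protodeboronation of the boronic acid wins. The fallback sets out from 15 and comes back at 17, using base-free tin transmetalation. (E)-Tributyl(hept-1-enyl)stannane F6 is made from hept-1-yne by radical hydrostannation (Bu3SnH, AIBN, heated with a slight excess of stannane so that the E isomer is favoured, then purified). It is coupled with 15 in a Stille reaction (PdCl2(PhCN)2, AsPh3, CuI, NMP, rt to 50 °C) to give 17.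

Further compounds
F1 | step 9 | siloxycyclopropane from 12 (CH2 bridging C6 and C2, anti to the C3 silyloxy group) | C[Si](C)(C)O[C@@]12C[C@]1(CO[Si](C)(C)C(C)(C)C)[C@@H](O[Si](C)(C)C(C)(C)C)[C@@H]3O[C@]23C/C=C(\C)C(=O)OC(C)(C)C
F2 | step 9 | ring-enlarged 3-chlorocyclohexanone (either configuration at the chlorinated carbon) | O=C1CC(Cl)(CO[Si](C)(C)C(C)(C)C)[C@@H](O[Si](C)(C)C(C)(C)C)[C@@H]2O[C@]12C/C=C(\C)C(=O)OC(C)(C)C
F3 | step 9 | tert-butyl (E)-4-[(1S,5R,6S)-5-(tert-butyldimethylsilyloxy)-4-[(tert-butyldimethylsilyloxy)methyl]-2-oxo-7-oxabicyclo[4.1.0]hept-3-en-1-yl]-2-methylbut-2-enoate | O=C1C=C(CO[Si](C)(C)C(C)(C)C)[C@@H](O[Si](C)(C)C(C)(C)C)[C@@H]2O[C@]12C/C=C(\C)C(=O)OC(C)(C)C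
F4 | step 9 | tert-butyl (E)-4-[(1S,5R,6S)-5-(tert-butyldimethylsilyloxy)-4-[(tert-butyldimethylsilyloxy)methyl]-3-iodo-2-oxo-7-oxabicyclo[4.1.0]hept-3-en-1-yl]-2-methylbut-2-enoate | O=C1C(I)=C(CO[Si](C)(C)C(C)(C)C)[C@@H](O[Si](C)(C)C(C)(C)C)[C@@H]2O[C@]12C/C=C(\C)C(=O)OC(C)(C)C
F5 | step 6 | lithium enolate of 7 | [Li]OC1=C[C@@H](O[Si](C)(C)C(C)(C)C)[C@@H]2O[C@]12C/C=C(\C)C(=O)OC(C)(C)C
F6 | step 10 | (E)-tributyl(hept-1-enyl)stannane | CCCCC/C=C/[Sn](CCCC)(CCCC)CCCC
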